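## Retrosynthetic overview

1. The target is epicatechin-(4β→6)-epicatechin-(4β→6)-epicatechin. The last operations are removal of three acetates, then one hydrogenolysis that strips twelve benzyl ethers and four aryl bromine blocking groups.
2. The key disconnections are the two C4–C6 interflavan bonds. Each is made by intermolecular Michael-type conjugate addition of the free C6 of a C8-brominated, benzylated ring A (a vinylogous enol ether) to the quinone methide oxocarbenium released from a 4β-(2-ethoxyethoxy)flavan. This is the Lewis-acid (Friedel–Crafts-like) form of a Michael addition, not an enolate addition. The middle→lower bond is formed first, the upper→middle bond second.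
3. All three units come from (−)-epicatechin by benzylation, DDQ oxidation at C4, 3-O-acetylation and NBS bromination. The lower unit is 8-bromo (nucleophile only). The middle unit is 8-bromo with a C4 leaving group. The upper unit is 6,8-dibromo with a C4 leaving group, so it can act only as an electrophile.
4. No ring has to be built: rings A, B and C of every unit and all 2,3-cis centres are bought with (−)-epicatechin. Only the two interflavan C4 centres are created (4β, anti to the 3-acetoxy group).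

Assumption: the SMILES is read as 2R,3R in all three units and 4S (3,4-trans) at both interflavan carbons, and commercial (−)-epicatechin (2R,3R) is the chiral source.

## Route

Step 1
Reactants: 1 (−)-epicatechin
Product: 2 (2R,3R)-5,7,3',4'-tetra-O-benzylepicatechin
Conditions: BnBr (4.4 equiv), K2CO3 (5 equiv), DMF, 0 °C → rt, Ar
Reagents that add atoms: benzyl bromide, BrCc1ccccc1
Why: Williamson ether synthesis in which carbonate deprotonates only the four phenols (not the C3 alcohol), and O-benzylation at or below room temperature leaves the 2R,3R centres untouched.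

Step 2
Reactants: 2 (2R,3R)-5,7,3',4'-tetra-O-benzylepicatechin
Product: 3 (2R,3R)-8-bromo-5,7,3',4'-tetra-O-benzylepicatechin
Conditions: NBS (1.0 equiv), CH2Cl2, −78 °C → 0 °C
Reagents that add atoms: N-bromosuccinimide, O=C1CCC(=O)N1Br
Why: Electrophilic aromatic bromination in which the trialkoxy ring A reacts far faster than ring B and NBS attacks C8 (next to the tied-back ring oxygen) in preference to the more crowded C6, which stays the only free ring A position.

Step 3
Reactants: 3 (2R,3R)-8-bromo-5,7,3',4'-tetra-O-benzylepicatechin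
Product: 4 (2R,3R)-3-O-acetyl-8-bromo-5,7,3',4'-tetra-O-benzylepicatechin
Conditions: Ac2O, pyridine, DMAP (cat.), CH2Cl2, rt
Reagents that add atoms: acetic anhydride, CC(=O)OC(C)=O
Why: DMAP-catalysed acylation of the only free hydroxyl, so that the C3 oxygen can neither act as an O-nucleophile nor consume the silyl triflate in the coupling, with no change at any stereocentre.

Step 4
Reactants: 2 (2R,3R)-5,7,3',4'-tetra-O-benzylepicatechin
Product: 6 (2R,3R,4S)-4β-(2-ethoxyethoxy)-5,7,3',4'-tetra-O-benzylepicatechin, via quinone methide oxocarbenium ion 5 (not isolated)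
Conditions: DDQ (2 equiv), 2-ethoxyethanol (5 equiv), CH2Cl2, rt
Reagents that add atoms: 2-ethoxyethanol, CCOCCO
Why: DDQ benzylic oxidation in which hydride abstraction from the electron-rich C4 gives cation 5, and the alcohol traps it from the β face, anti to the axial C3 oxygen, giving the 3,4-trans (4S) ether.

Step 5
Reactants: 6 (2R,3R,4S)-4β-(2-ethoxyethoxy)-5,7,3',4'-tetra-O-benzylepicatechin
Product: 7 (2R,3R,4S)-3-O-acetyl-4β-(2-ethoxyethoxy)-5,7,3',4'-tetra-O-benzylepicatechin
Conditions: Ac2O, pyridine, DMAP (cat.), CH2Cl2, rt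
Reagents that add atoms: acetic anhydride, CC(=O)OC(C)=O
Why: DMAP-catalysed acylation that installs the 3-acetate, which later shields the α face of the C4 cation (acetoxonium participation) and blocks O-alkylation.

Step 6
Reactants: 7 (2R,3R,4S)-3-O-acetyl-4β-(2-ethoxyethoxy)-5,7,3',4'-tetra-O-benzylepicatechin
Product: 8 (2R,3R,4S)-3-O-acetyl-8-bromo-4β-(2-ethoxyethoxy)-5,7,3',4'-tetra-O-benzylepicatechin
Conditions: NBS (1.05 equiv), NaHCO3 (solid), CH2Cl2, −78 °C → 0 °C
Reagents that add atoms: N-bromosuccinimide, O=C1CCC(=O)N1Br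
Why: Electrophilic aromatic bromination under buffered neutral conditions (the C4 ether is untouched) blocks C8 as in step 2, so this unit can later be arylated only at C6.

Step 7
Reactants: 8 (2R,3R,4S)-3-O-acetyl-8-bromo-4β-(2-ethoxyethoxy)-5,7,3',4'-tetra-O-benzylepicatechin; 4 (2R,3R)-3-O-acetyl-8-bromo-5,7,3',4'-tetra-O-benzylepicatechin
Product: 10 dimer 3-O-acetyl-8-bromo-5,7,3',4'-tetra-O-benzylepicatechin-(4β→6)-3-O-acetyl-8-bromo-5,7,3',4'-tetra-O-benzylepicatechin, via brominated quinone methide oxocarbenium ion 9 (not isolated)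
Conditions: 4 (4 equiv, excess recovered), TMSOTf (0.2 equiv), 4 Å MS, CH2Cl2, −78 → −40 °C, 8 added over 1 h; then Et3N
Reagents that add atoms: none
Why: TMSOTf ionises the C4 ether to the O-benzyl quinone methide oxocarbenium 9, and C6 of 4 (its only free ring A carbon, C8 being brominated) adds to the methide carbon in an intermolecular Michael-type conjugate addition (Mukaiyama–Michael/Friedel–Crafts manifold), with attack anti to the 3-acetoxy group setting the new centre as 4β (3,4-trans).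

Step 8
Reactants: 7 (2R,3R,4S)-3-O-acetyl-4β-(2-ethoxyethoxy)-5,7,3',4'-tetra-O-benzylepicatechin
Product: 11 (2R,3R,4S)-3-O-acetyl-6,8-dibromo-4β-(2-ethoxyethoxy)-5,7,3',4'-tetra-O-benzylepicatechin
Conditions: NBS (2.3 equiv), NaHCO3 (solid), CH2Cl2, −20 °C → rt, dark
Reagents that add atoms: N-bromosuccinimide, O=C1CCC(=O)N1Br
Why: Twofold electrophilic aromatic bromination in which C8 reacts first and the second equivalent of NBS takes the remaining C6 between the two benzyloxy groups, so this unit has no nucleophilic ring A carbon left and can act only as an electrophile, while the solid bicarbonate keeps the C4 ether intact.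

Step 9
Reactants: 11 (2R,3R,4S)-3-O-acetyl-6,8-dibromo-4β-(2-ethoxyethoxy)-5,7,3',4'-tetra-O-benzylepicatechin; 10 dimer 3-O-acetyl-8-bromo-5,7,3',4'-tetra-O-benzylepicatechin-(4β→6)-3-O-acetyl-8-bromo-5,7,3',4'-tetra-O-benzylepicatechin
Product: 13 trimer 3-O-acetyl-6,8-dibromo-5,7,3',4'-tetra-O-benzylepicatechin-(4β→6)-3-O-acetyl-8-bromo-5,7,3',4'-tetra-O-benzylepicatechin-(4β→6)-3-O-acetyl-8-bromo-5,7,3',4'-tetra-O-benzylepicatechin, via dibrominated quinone methide oxocarbenium ion 12 (not isolated)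
Conditions: 10 (1 equiv), 11 (1.5 equiv), TMSOTf (0.5 equiv), 4 Å MS, CH2Cl2, −78 → −20 °C; then Et3N
Reagents that add atoms: none
Why: TMSOTf ionises the C4 ether of 11 to cation 12, which cannot arylate itself, and the only free ring A carbon of 10 (C6 of its upper unit) adds to the methide carbon in the same Michael-type conjugate addition, β-face attack anti to the 3-acetoxy group setting the second interflavan centre as 4β (3,4-trans).

Step 10
Reactants: 13 trimer 3-O-acetyl-6,8-dibromo-5,7,3',4'-tetra-O-benzylepicatechin-(4β→6)-3-O-acetyl-8-bromo-5,7,3',4'-tetra-O-benzylepicatechin-(4β→6)-3-O-acetyl-8-bromo-5,7,3',4'-tetra-O-benzylepicatechin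
Product: 14 trimer 6,8-dibromo-5,7,3',4'-tetra-O-benzylepicatechin-(4β→6)-8-bromo-5,7,3',4'-tetra-O-benzylepicatechin-(4β→6)-8-bromo-5,7,3',4'-tetra-O-benzylepicatechin
Conditions: NaOMe (0.3 equiv), MeOH/THF 1:1, rt → 40 °C
Reagents that add atoms: none
Why: Zemplén transesterification in which catalytic methoxide passes the three acetyl groups to methanol, while aryl bromides, benzyl ethers and all stereocentres are inert because no free phenol is present to open ring C.

Step 11
Reactants: 14 trimer 6,8-dibromo-5,7,3',4'-tetra-O-benzylepicatechin-(4β→6)-8-bromo-5,7,3',4'-tetra-O-benzylepicatechin-(4β→6)-8-bromo-5,7,3',4'-tetra-O-benzylepicatechin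
Product: 15 epicatechin-(4β→6)-epicatechin-(4β→6)-epicatechin (target)
Conditions: H2 (1 atm), 20% Pd(OH)2/C, NaOAc (5 equiv), THF/MeOH/H2O 20:20:1, rt
Reagents that add atoms: none
Why: Catalytic hydrogenolysis in which Pd(OH)2/C cleaves the twelve O-benzyl ethers and the four aryl C–Br bonds in one operation, the acetate buffer takes up HBr so the acid-labile interflavan bonds survive, and no C–C bond or stereocentre is affected.

## Compound list

1 | (−)-epicatechin, (2R,3R) | Oc1cc(O)c2c(c1)O[C@H](c1ccc(O)c(O)c1)[C@H](O)C2 | starting material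

2 | (2R,3R)-5,7,3',4'-tetra-O-benzylepicatechin | c1ccccc1COc1cc(OCc2ccccc2)c2c(c1)O[C@H](c1ccc(OCc3ccccc3)c(OCc3ccccc3)c1)[C@H](O)C2 | intermediate

3 | (2R,3R)-8-bromo-5,7,3',4'-tetra-O-benzylepicatechin | c1ccccc1COc1cc(OCc2ccccc2)c2c(c1Br)O[C@H](c1ccc(OCc3ccccc3)c(OCc3ccccc3)c1)[C@H](O)C2 | intermediate

4 | (2R,3R)-3-O-acetyl-8-bromo-5,7,3',4'-tetra-O-benzylepicatechin (nucleophile, lower unit) | c1ccccc1COc1cc(OCc2ccccc2)c2c(c1Br)O[C@H](c1ccc(OCc3ccccc3)c(OCc3ccccc3)c1)[C@H](OC(C)=O)C2 | intermediate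

5 | quinone methide oxocarbenium ion from 2 (C4=C4a, 7-O-benzyl oxonium; C2 and C3 as in 2) | c1ccccc1C[O+]=C1C=C(OCc2ccccc2)C=2C(=C1)O[C@H](c1ccc(OCc3ccccc3)c(OCc3ccccc3)c1)[C@H](O)C=2 | intermediate (not isolated)

6 | (2R,3R,4S)-4β-(2-ethoxyethoxy)-5,7,3',4'-tetra-O-benzylepicatechin | c1ccccc1COc1cc(OCc2ccccc2)c2c(c1)O[C@H](c1ccc(OCc3ccccc3)c(OCc3ccccc3)c1)[C@H](O)[C@H]2OCCOCC | intermediate

7 | (2R,3R,4S)-3-O-acetyl-4β-(2-ethoxyethoxy)-5,7,3',4'-tetra-O-benzylepicatechin | c1ccccc1COc1cc(OCc2ccccc2)c2c(c1)O[C@H](c1ccc(OCc3ccccc3)c(OCc3ccccc3)c1)[C@H](OC(C)=O)[C@H]2OCCOCC | intermediate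

8 | (2R,3R,4S)-3-O-acetyl-8-bromo-4β-(2-ethoxyethoxy)-5,7,3',4'-tetra-O-benzylepicatechin (electrophile, middle unit) | c1ccccc1COc1cc(OCc2ccccc2)c2c(c1Br)O[C@H](c1ccc(OCc3ccccc3)c(OCc3ccccc3)c1)[C@H](OC(C)=O)[C@H]2OCCOCC | intermediate

9 | brominated quinone methide oxocarbenium ion from 8 (C4=C4a, 7-O-benzyl oxonium, 8-Br; C2 and C3 as in 8) | c1ccccc1C[O+]=C1C=C(OCc2ccccc2)C=2C(=C1Br)O[C@H](c1ccc(OCc3ccccc3)c(OCc3ccccc3)c1)[C@H](OC(C)=O)C=2 | intermediate (not isolated)

10 | dimer 3-O-acetyl-8-bromo-5,7,3',4'-tetra-O-benzylepicatechin-(4β→6)-3-O-acetyl-8-bromo-5,7,3',4'-tetra-O-benzylepicatechin (all 2R,3R; interflavan carbon 4β, 3,4-trans) | c1ccccc1COc1cc(OCc2ccccc2)c2c(c1Br)O[C@H](c1ccc(OCc3ccccc3)c(OCc3ccccc3)c1)[C@H](OC(C)=O)[C@H]2c1c(OCc2ccccc2)c(Br)c3c(c1OCc4ccccc4)C[C@@H](OC(C)=O)[C@@H](c1ccc(OCc4ccccc4)c(OCc4ccccc4)c1)O3 | intermediate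

11 | (2R,3R,4S)-3-O-acetyl-6,8-dibromo-4β-(2-ethoxyethoxy)-5,7,3',4'-tetra-O-benzylepicatechin (electrophile, upper unit) | c1ccccc1COc1c(Br)c(OCc2ccccc2)c2c(c1Br)O[C@H](c1ccc(OCc3ccccc3)c(OCc3ccccc3)c1)[C@H](OC(C)=O)[C@H]2OCCOCC | intermediate

12 | dibrominated quinone methide oxocarbenium ion from 11 (C4=C4a, 7-O-benzyl oxonium, 6-Br and 8-Br; C2 and C3 as in 11) | c1ccccc1C[O+]=C1C(Br)=C(OCc2ccccc2)C=2C(=C1Br)O[C@H](c1ccc(OCc3ccccc3)c(OCc3ccccc3)c1)[C@H](OC(C)=O)C=2 | intermediate (not isolated)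

13 | trimer, tri-O-acetyl-tetrabromo-dodeca-O-benzyl epicatechin-(4β→6)-epicatechin-(4β→6)-epicatechin (3-OAc on every unit; 6,8-Br2 on the upper unit, 8-Br on the middle and lower units; all 2R,3R; both interflavan carbons 4β) | c1ccccc1COc1c(Br)c(OCc2ccccc2)c2c(c1Br)O[C@H](c1ccc(OCc3ccccc3)c(OCc3ccccc3)c1)[C@H](OC(C)=O)[C@H]2c1c(OCc2ccccc2)c(Br)c2c(c1OCc3ccccc3)[C@H](c1c(OCc3ccccc3)c(Br)c3c(c1OCc4ccccc4)C[C@@H](OC(C)=O)[C@@H](c1ccc(OCc4ccccc4)c(OCc4ccccc4)c1)O3)[C@@H](OC(C)=O)[C@@H](c1ccc(OCc3ccccc3)c(OCc3ccccc3)c1)O2 | intermediate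

14 | trimer, tetrabromo-dodeca-O-benzyl epicatechin-(4β→6)-epicatechin-(4β→6)-epicatechin (free 3-OH on every unit; bromines as in 13) | c1ccccc1COc1c(Br)c(OCc2ccccc2)c2c(c1Br)O[C@H](c1ccc(OCc3ccccc3)c(OCc3ccccc3)c1)[C@H](O)[C@H]2c1c(OCc2ccccc2)c(Br)c2c(c1OCc3ccccc3)[C@H](c1c(OCc3ccccc3)c(Br)c3c(c1OCc4ccccc4)C[C@@H](O)[C@@H](c1ccc(OCc4ccccc4)c(OCc4ccccc4)c1)O3)[C@@H](O)[C@@H](c1ccc(OCc3ccccc3)c(OCc3ccccc3)c1)O2 | intermediate

15 | epicatechin-(4β→6)-epicatechin-(4β→6)-epicatechin, CNP0163146.2 (upper and middle units 2R,3R,4S; lower unit 2R,3R) | Oc1cc(O)c2c(c1)O[C@H](c1ccc(O)c(O)c1)[C@H](O)[C@H]2c1c(O)cc2c(c1O)[C@H](c1c(O)cc3c(c1O)C[C@@H](O)[C@@H](c1ccc(O)c(O)c1)O3)[C@@H](O)[C@@H](c1ccc(O)c(O)c1)O2 | target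

## Totals and risks

Total step count: 11.
Longest linear sequence: 8 steps (1 → 2 → 6 → 7 → 8 → 10 → 13 → 14 → 15; steps 1, 4, 5, 6, 7, 9, 10, 11).

Three steps most likely to fail:

Step 7. C6 of the C8-brominated nucleophile is the less reactive ring A position, and under silyl triflate the electrophile 8 can arylate itself or the product through a free C6. The fallback sets out from 8 and comes back at 10, replacing hard Lewis-acid ionisation of an ether by thiophilic activation of a sulfide. Compound 8 is treated with phenylmethanethiol and BF3·OEt2 (CH2Cl2, −78 → −20 °C), the thiol entering at C4 from the β face, to give 3-O-acetyl-8-bromo-4β-benzylsulfanyl-5,7,3',4'-tetra-O-benzylepicatechin F1. F1 and 4 (4 equiv) are then joined with AgBF4 (1.5 equiv, THF, 0 °C → rt, dark, 2,6-di-tert-butyl-4-methylpyridine as acid scavenger). The silver salt removes the sulfur irreversibly as its thiolate and releases the C4 cation with no silyl triflate present, so the sluggish C6 nucleophile can be given more time and temperature. The product is 10.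

Step 9. The nucleophilic carbon of dimer 10 is flanked by two benzyloxy groups and sits next to the first interflavan bond, and the dibrominated cation is more crowded and less stabilised than the monobrominated one. The fallback sets out from 8 and comes back at 13, reversing the order of bond formation with an orthogonal leaving group so that a monomer is the nucleophile in both couplings. Compound 8 with 2,6-dimethylbenzenethiol and BF3·OEt2 (CH2Cl2, −78 → −20 °C) gives 3-O-acetyl-8-bromo-4β-(2,6-dimethylphenylsulfanyl)-5,7,3',4'-tetra-O-benzylepicatechin F2. F2 (3 equiv) then acts as the nucleophile through its free C6 towards 11 under BF3·OEt2 (CH2Cl2, −78 → −30 °C), its hindered C4–S bond being inert to the hard Lewis acid. This gives the upper–middle dimer 3-O-acetyl-6,8-dibromo-5,7,3',4'-tetra-O-benzylepicatechin-(4β→6)-3-O-acetyl-8-bromo-4β-(2,6-dimethylphenylsulfanyl)-5,7,3',4'-tetra-O-benzylepicatechin F3, which has no free ring A carbon. Soft activation of F3 with I2 and Ag2O (CH2Cl2, −40 → 0 °C) in the presence of 4 (4 equiv) forms the second interflavan bond and delivers 13.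

Step 11. Four aryl bromides and twelve benzyl ethers must go in one hydrogenation, and HBr, catalyst poisoning or incomplete debenzylation are possible. The fallback sets out from 14 and comes back at 15, removing bromine by organometallic means before any hydrogenation. Compound 14 is treated with n-BuLi (15 equiv, of which three are consumed by the hydroxyls; THF, −78 °C, 20 min) and quenched cold with MeOH. Halogen–lithium exchange and protonation give the bromine-free trimer 5,7,3',4'-tetra-O-benzylepicatechin-(4β→6)-5,7,3',4'-tetra-O-benzylepicatechin-(4β→6)-5,7,3',4'-tetra-O-benzylepicatechin F4. F4 is then hydrogenolysed (H2, Pd(OH)2/C, THF/MeOH/H2O, rt, no base, no HBr formed) to 15.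

## Further compounds

F1 | step 7 | 3-O-acetyl-8-bromo-4β-benzylsulfanyl-5,7,3',4'-tetra-O-benzylepicatechin | c1ccccc1COc1cc(OCc2ccccc2)c2c(c1Br)O[C@H](c1ccc(OCc3ccccc3)c(OCc3ccccc3)c1)[C@H](OC(C)=O)[C@H]2SCc1ccccc1
F2 | step 9 | 3-O-acetyl-8-bromo-4β-(2,6-dimethylphenylsulfanyl)-5,7,3',4'-tetra-O-benzylepicatechin | c1ccccc1COc1cc(OCc2ccccc2)c2c(c1Br)O[C@H](c1ccc(OCc3ccccc3)c(OCc3ccccc3)c1)[C@H](OC(C)=O)[C@H]2Sc1c(C)cccc1C
F3 | step 9 | 3-O-acetyl-6,8-dibromo-5,7,3',4'-tetra-O-benzylepicatechin-(4β→6)-3-O-acetyl-8-bromo-4β-(2,6-dimethylphenylsulfanyl)-5,7,3',4'-tetra-O-benzylepicatechin | c1ccccc1COc1c(Br)c(OCc2ccccc2)c2c(c1Br)O[C@H](c1ccc(OCc3ccccc3)c(OCc3ccccc3)c1)[C@H](OC(C)=O)[C@H]2c1c(OCc2ccccc2)c(Br)c2c(c1OCc3ccccc3)[C@H](Sc1c(C)cccc1C)[C@@H](OC(C)=O)[C@@H](c1ccc(OCc3ccccc3)c(OCc3ccccc3)c1)O2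
F4 | step 11 | 5,7,3',4'-tetra-O-benzylepicatechin-(4β→6)-5,7,3',4'-tetra-O-benzylepicatechin-(4β→6)-5,7,3',4'-tetra-O-benzylepicatechin | c1ccccc1COc1cc(OCc2ccccc2)c2c(c1)O[C@H](c1ccc(OCc3ccccc3)c(OCc3ccccc3)c1)[C@H](O)[C@H]2c1c(OCc2ccccc2)cc2c(c1OCc3ccccc3)[C@H](c1c(OCc3ccccc3)cc3c(c1OCc4ccccc4)C[C@@H](O)[C@@H](c1ccc(OCc4ccccc4)c(OCc4ccccc4)c1)O3)[C@@H](O)[C@@H](c1ccc(OCc3ccccc3)c(OCc3ccccc3)c1)O2
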